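**Plan**
- Retrosynthesis: the C2–C3 bond of ring C is cut first, giving a diazomethyl ketone on ring A whose ortho oxygen carries an O–CH2–aryl ether. The O1–C2 ether bond is cut next (ring A phenol + ring B benzyl alcohol), then the biaryl bond C5'–C6'' (ring B boronate + 6-iodoapigenin ether).
- Forward: apigenin supplies both flavone rings ready-made and is iodinated at C6''. Suzuki coupling joins ring B, Mitsunobu etherification joins ring A, diazo transfer arms the acetyl group, ring C is closed last, and one global deprotection follows.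
- Enabling feature: in the open precursor the future C2 is a CH2 that is both benzylic to ring B and bonded to O1. Ring A holds the acyl carbenoid carbon (future C3) ortho to that oxygen, 1,6 to these hydridic C–H bonds.
- Stereochemistry: C2 (S) is the only stereocentre. It is set in the ring closure by a chiral dirhodium carboxylate that selects one of the two enantiotopic C2 hydrogens, and only one non-basic step follows.

Key step: step 11

Assumption: Rh2(PTTL)4 is taken to give asymmetric induction in step 11; whichever catalyst enantiomer proves to favour the (2S) product is used.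

**Route**

Step 1
Reactants: 1 apigenin
Product: 2 7,4'-di-O-benzylapigenin
Conditions: BnBr (2.2 equiv), K2CO3, DMF, rt
Reagents that add atoms: benzyl bromide BrCc1ccccc1
Why: Williamson etherification should take the two acidic, non-chelated phenols (7-OH and 4'-OH) and leave the 5-OH, which is hydrogen-bonded to the C4 carbonyl, free.

Step 2
Reactants: 2 7,4'-di-O-benzylapigenin
Product: 3 7,4'-di-O-benzyl-6-iodoapigenin
Conditions: BnMe3N+ ICl2− (1.05 equiv), CaCO3, CH2Cl2/MeOH, rt
Reagents that add atoms: benzyltrimethylammonium dichloroiodate C[N+](C)(C)Cc1ccccc1.Cl[I-]Cl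
Why: Electrophilic aromatic iodination of a 5-hydroxy-7-alkoxyflavone with dichloroiodate should go ortho to the free 5-OH, at C6, the known regiochemistry for this substrate class, with CaCO3 taking up the HCl.

Step 3
Reactants: 3 7,4'-di-O-benzyl-6-iodoapigenin
Product: 4 5,7,4'-tri-O-benzyl-6-iodoapigenin
Conditions: BnBr, K2CO3, DMF, 70 °C
Reagents that add atoms: benzyl bromide BrCc1ccccc1
Why: Williamson etherification under more forcing conditions should cap the chelated, hindered 5-OH so that the iodide enters the coupling fully protected.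

Step 4
Reactants: 5 3-bromo-4,5-dihydroxybenzaldehyde
Product: 6 3,4-bis(benzyloxy)-5-bromobenzaldehyde
Conditions: BnBr (2.3 equiv), K2CO3, DMF, 60 °C
Reagents that add atoms: benzyl bromide BrCc1ccccc1
Why: Double Williamson etherification of the catechol; the aldehyde is not enolisable and should be untouched.

Step 5
Reactants: 6 3,4-bis(benzyloxy)-5-bromobenzaldehyde
Product: 7 3,4-bis(benzyloxy)-5-(4,4,5,5-tetramethyl-1,3,2-dioxaborolan-2-yl)benzaldehyde
Conditions: B2pin2, Pd(dppf)Cl2 (3 mol %), KOAc, 1,4-dioxane, 90 °C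
Reagents that add atoms: bis(pinacolato)diboron CC1(C)OB(OC1(C)C)B1OC(C)(C)C(C)(C)O1
Why: Miyaura borylation of an aryl bromide; the weak base KOAc tolerates the aldehyde and should suppress homocoupling.

Step 6
Reactants: 4 5,7,4'-tri-O-benzyl-6-iodoapigenin; 7 3,4-bis(benzyloxy)-5-(4,4,5,5-tetramethyl-1,3,2-dioxaborolan-2-yl)benzaldehyde
Product: 8 3,4-bis(benzyloxy)-5-(5,7,4'-tri-O-benzylapigenin-6-yl)benzaldehyde
Conditions: Pd(OAc)2 (5 mol %), SPhos (10 mol %), K3PO4, toluene/H2O, 90 °C
Reagents that add atoms: none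
Why: Suzuki–Miyaura coupling; zerovalent palladium carrying the bulky dialkylbiarylphosphine should form the tri-ortho-substituted biaryl bond, a connection precedented for 6-iodo-5,7-dialkoxyflavones with ortho-alkoxyarylboronates.

Step 7
Reactants: 8 3,4-bis(benzyloxy)-5-(5,7,4'-tri-O-benzylapigenin-6-yl)benzaldehyde
Product: 9 [3,4-bis(benzyloxy)-5-(5,7,4'-tri-O-benzylapigenin-6-yl)phenyl]methanol
Conditions: NaBH4, THF/MeOH, 0 °C
Reagents that add atoms: none
Why: Borohydride reduction should take the aldehyde only, because the flavone carbonyl is a vinylogous ester and inert at 0 °C.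

Step 8
Reactants: 10 1-(2,4-dihydroxy-6-methoxyphenyl)ethanone
Product: 11 1-(4-benzyloxy-2-hydroxy-6-methoxyphenyl)ethanone
Conditions: BnBr (1.05 equiv), K2CO3, acetone, reflux
Reagents that add atoms: benzyl bromide BrCc1ccccc1
Why: Williamson etherification should select the non-chelated 4-OH over the 2-OH, which is hydrogen-bonded to the acetyl group.

Step 9
Reactants: 9 [3,4-bis(benzyloxy)-5-(5,7,4'-tri-O-benzylapigenin-6-yl)phenyl]methanol; 11 1-(4-benzyloxy-2-hydroxy-6-methoxyphenyl)ethanone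
Product: 12 1-{4-benzyloxy-2-methoxy-6-[3,4-bis(benzyloxy)-5-(5,7,4'-tri-O-benzylapigenin-6-yl)benzyloxy]phenyl}ethanone
Conditions: PPh3, DIAD, THF, 0 °C to rt
Reagents that add atoms: none
Why: Mitsunobu etherification of a primary benzylic alcohol with an ortho-acyl phenol (pKa about 10) should form the future O1–C2 bond under neutral conditions; no stereocentre is involved.

Step 10
Reactants: 12 1-{4-benzyloxy-2-methoxy-6-[3,4-bis(benzyloxy)-5-(5,7,4'-tri-O-benzylapigenin-6-yl)benzyloxy]phenyl}ethanone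
Product: 14 2-diazo-1-{4-benzyloxy-2-methoxy-6-[3,4-bis(benzyloxy)-5-(5,7,4'-tri-O-benzylapigenin-6-yl)benzyloxy]phenyl}ethanone, via trifluoromethyl 1,3-diketone 13 (not isolated)
Conditions: LiN(SiMe3)2, THF, −78 °C; CF3CO2CH2CF3; aq HCl work-up; then MsN3, Et3N, H2O (1 equiv), MeCN, rt
Reagents that add atoms: methanesulfonyl azide CS(=O)(=O)N=[N+]=[N-] (the diazo nitrogens of 14); 2,2,2-trifluoroethyl trifluoroacetate O=C(OCC(F)(F)F)C(F)(F)F (the trifluoroacetyl group of 13 only)
Why: Danheiser detrifluoroacetylative diazo transfer: the methyl ketone, the only enolisable site, is trifluoroacetylated, the activated diketone takes the diazo group from the sulfonyl azide, and the trifluoroacetyl group leaves as the sulfonamide to give the terminal diazo ketone.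

Step 11
Reactants: 14 2-diazo-1-{4-benzyloxy-2-methoxy-6-[3,4-bis(benzyloxy)-5-(5,7,4'-tri-O-benzylapigenin-6-yl)benzyloxy]phenyl}ethanone
Product: 15 (2S)-7-benzyloxy-5-methoxy-2-[3,4-bis(benzyloxy)-5-(5,7,4'-tri-O-benzylapigenin-6-yl)phenyl]chroman-4-one
Conditions: Rh2(PTTL)4 (dirhodium tetrakis[N-phthaloyl-tert-leucinate], 1 mol %, enantiomer giving the (2S) configuration), 4 Å MS, CH2Cl2, slow addition of 14, 0 °C to rt
Reagents that add atoms: none
Why: The divalent rhodium carboxylate dimer should expel N2 from 14 to give an electrophilic rhodium carbenoid at the future C3, which inserts in a concerted, asynchronous three-centre step with hydride-transfer character into one C–H bond of the O1–CH2–aryl group, forming the C2–C3 bond and releasing the catalyst. The closest known reaction type is the dirhodium-carboxylate-catalysed intramolecular C–H insertion of 2-alkoxyaryl diazo ketones at the ether α-carbon to give chroman-4-ones, including enantioselective variants with chiral carboxylate ligands. Ring C is closed as a six-membered ring by 1,6-insertion through a chair-like transition state whose ring atoms are the carbenoid carbon, C4, C4a, C8a, O1 and C2. The only new stereocentre, C2, is under catalyst control: the chiral carboxylate wall makes the two enantiotopic benzylic hydrogens unequal, and insertion into one of them gives the (2S) product. The step needs site selectivity for this CH2 over the C–H bonds of the 5-O-methyl group, over capture of the carbenoid by an ether oxygen (oxonium ylide, then 1,2-shift of the benzyl group) and over carbenoid dimerisation; the doubly activated C–H bond (benzylic to the electron-rich ring B and α to O1), the low nucleophilicity of aryl ether oxygens conjugated to the ketone, the absence of a benzyl ether on the other ortho oxygen, and slow addition at high dilution should secure it.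

Step 12
Reactants: 15 (2S)-7-benzyloxy-5-methoxy-2-[3,4-bis(benzyloxy)-5-(5,7,4'-tri-O-benzylapigenin-6-yl)phenyl]chroman-4-one
Product: 16 (2S)-5,7-dihydroxy-2-{3,4-dihydroxy-5-[5,7-dihydroxy-2-(4-hydroxyphenyl)-4-oxo-4H-chromen-6-yl]phenyl}chroman-4-one
Conditions: BCl3 (excess), C6HMe5, CH2Cl2, −78 to 0 °C; then MeOH/H2O
Reagents that add atoms: none
Why: Lewis-acid dealkylation: BCl3 with pentamethylbenzene as a non-basic cation scavenger should cleave the six aryl benzyl ethers at low temperature and, on warming, the peri 5-O-methyl group through its boron chelate with the C4 carbonyl, under non-basic conditions that give no retro-oxa-Michael opening at C2.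

**Compound list**

1 | apigenin (5,7-dihydroxy-2-(4-hydroxyphenyl)-4H-chromen-4-one) | O=c1cc(-c2ccc(O)cc2)oc2cc(O)cc(O)c12 | starting material
2 | 7,4'-di-O-benzylapigenin | O=c1cc(-c2ccc(OCc3ccccc3)cc2)oc2cc(OCc3ccccc3)cc(O)c12 | intermediate
3 | 7,4'-di-O-benzyl-6-iodoapigenin | O=c1cc(-c2ccc(OCc3ccccc3)cc2)oc2cc(OCc3ccccc3)c(I)c(O)c12 | intermediate
4 | 5,7,4'-tri-O-benzyl-6-iodoapigenin | O=c1cc(-c2ccc(OCc3ccccc3)cc2)oc2cc(OCc3ccccc3)c(I)c(OCc3ccccc3)c12 | intermediate
5 | 3-bromo-4,5-dihydroxybenzaldehyde | O=Cc1cc(O)c(O)c(Br)c1 | starting material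
6 | 3,4-bis(benzyloxy)-5-bromobenzaldehyde | O=Cc1cc(OCc2ccccc2)c(OCc2ccccc2)c(Br)c1 | intermediate
7 | 3,4-bis(benzyloxy)-5-(4,4,5,5-tetramethyl-1,3,2-dioxaborolan-2-yl)benzaldehyde | O=Cc1cc(OCc2ccccc2)c(OCc2ccccc2)c(B2OC(C)(C)C(C)(C)O2)c1 | intermediate
8 | 3,4-bis(benzyloxy)-5-(5,7,4'-tri-O-benzylapigenin-6-yl)benzaldehyde | O=Cc1cc(OCc2ccccc2)c(OCc2ccccc2)c(-c2c(OCc3ccccc3)cc3oc(-c4ccc(OCc5ccccc5)cc4)cc(=O)c3c2OCc2ccccc2)c1 | intermediate
9 | [3,4-bis(benzyloxy)-5-(5,7,4'-tri-O-benzylapigenin-6-yl)phenyl]methanol | OCc1cc(OCc2ccccc2)c(OCc2ccccc2)c(-c2c(OCc3ccccc3)cc3oc(-c4ccc(OCc5ccccc5)cc4)cc(=O)c3c2OCc2ccccc2)c1 | intermediate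
10 | 1-(2,4-dihydroxy-6-methoxyphenyl)ethanone | CC(=O)c1c(O)cc(O)cc1OC | starting material
11 | 1-(4-benzyloxy-2-hydroxy-6-methoxyphenyl)ethanone | CC(=O)c1c(O)cc(OCc2ccccc2)cc1OC | intermediate
12 | 1-{4-benzyloxy-2-methoxy-6-[3,4-bis(benzyloxy)-5-(5,7,4'-tri-O-benzylapigenin-6-yl)benzyloxy]phenyl}ethanone | CC(=O)c1c(OCc2cc(OCc3ccccc3)c(OCc3ccccc3)c(-c3c(OCc4ccccc4)cc4oc(-c5ccc(OCc6ccccc6)cc5)cc(=O)c4c3OCc3ccccc3)c2)cc(OCc2ccccc2)cc1OC | intermediate
13 | 4,4,4-trifluoro-1-{4-benzyloxy-2-methoxy-6-[3,4-bis(benzyloxy)-5-(5,7,4'-tri-O-benzylapigenin-6-yl)benzyloxy]phenyl}butane-1,3-dione (not isolated) | O=C(CC(=O)C(F)(F)F)c1c(OCc2cc(OCc3ccccc3)c(OCc3ccccc3)c(-c3c(OCc4ccccc4)cc4oc(-c5ccc(OCc6ccccc6)cc5)cc(=O)c4c3OCc3ccccc3)c2)cc(OCc2ccccc2)cc1OC | intermediate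
14 | 2-diazo-1-{4-benzyloxy-2-methoxy-6-[3,4-bis(benzyloxy)-5-(5,7,4'-tri-O-benzylapigenin-6-yl)benzyloxy]phenyl}ethanone | [N-]=[N+]=CC(=O)c1c(OCc2cc(OCc3ccccc3)c(OCc3ccccc3)c(-c3c(OCc4ccccc4)cc4oc(-c5ccc(OCc6ccccc6)cc5)cc(=O)c4c3OCc3ccccc3)c2)cc(OCc2ccccc2)cc1OC | intermediate
15 | (2S)-7-benzyloxy-5-methoxy-2-[3,4-bis(benzyloxy)-5-(5,7,4'-tri-O-benzylapigenin-6-yl)phenyl]chroman-4-one | O=C1C[C@@H](c2cc(OCc3ccccc3)c(OCc3ccccc3)c(-c3c(OCc4ccccc4)cc4oc(-c5ccc(OCc6ccccc6)cc5)cc(=O)c4c3OCc3ccccc3)c2)Oc2cc(OCc3ccccc3)cc(OC)c21 | intermediate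
16 | (2S)-5,7-dihydroxy-2-{3,4-dihydroxy-5-[5,7-dihydroxy-2-(4-hydroxyphenyl)-4-oxo-4H-chromen-6-yl]phenyl}chroman-4-one | O=C1C[C@@H](c2cc(O)c(O)c(-c3c(O)cc4oc(-c5ccc(O)cc5)cc(=O)c4c3O)c2)Oc2cc(O)cc(O)c21 | target

**Summary**

Total steps: 12. Longest linear sequence: 9 steps (steps 1, 2, 3, 6, 7, 9, 10, 11 and 12, from apigenin).

Steps most likely to fail:

1. Step 11. The carbenoid may be diverted to oxonium-ylide formation at O1 with 1,2-migration of the benzyl group, or the catalyst may discriminate poorly between the two enantiotopic hydrogens. Fallback, setting out from 8 and 11: Claisen–Schmidt condensation (KOH, EtOH/THF, rt) should give the 2'-hydroxychalcone F1. Heating with NaOAc in EtOH should close ring C by oxa-Michael addition to give the racemic flavanone F2. Preparative HPLC on a chiral stationary phase should separate the (2S)-enantiomer from the (2R)-enantiomer F3. The route is rejoined at 15.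

2. Step 12. The Lewis acid may induce heterolysis of the O1–C2 bond with loss of configuration, and benzyl cations may C-alkylate the phloroglucinol-type rings. Fallback, setting out from 15: hydrogenolysis (H2, Pd(OH)2/C, THF/MeOH, rt) should remove the six benzyl groups under neutral conditions to give the 5-O-methyl ether F4. Chelation-controlled demethylation of the peri methoxy group (AlCl3, MeCN, rt) should then give 16, where the route is rejoined.

3. Step 6. Transmetalation at the doubly ortho-alkoxylated arylpalladium iodide may be slow, so that protodeboronation of the boronate and hydrodeiodination of the iodide overtake coupling. Fallback, setting out from 6: stannylation (Bu3SnSnBu3, Pd(PPh3)4, toluene, 110 °C) should give the arylstannane F5. Stille coupling of this with 4 under base-free conditions (Pd(PPh3)4, CuI, CsF, DMF, 60 °C) should give 8, where the route is rejoined.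

**Further compounds**

F1 | step 11 | (E)-1-(4-benzyloxy-2-hydroxy-6-methoxyphenyl)-3-[3,4-bis(benzyloxy)-5-(5,7,4'-tri-O-benzylapigenin-6-yl)phenyl]prop-2-en-1-one | O=C(/C=C/c1cc(OCc2ccccc2)c(OCc2ccccc2)c(-c2c(OCc3ccccc3)cc3oc(-c4ccc(OCc5ccccc5)cc4)cc(=O)c3c2OCc2ccccc2)c1)c1c(O)cc(OCc2ccccc2)cc1OC
F2 | step 11 | racemic 7-benzyloxy-5-methoxy-2-[3,4-bis(benzyloxy)-5-(5,7,4'-tri-O-benzylapigenin-6-yl)phenyl]chroman-4-one | O=C1CC(c2cc(OCc3ccccc3)c(OCc3ccccc3)c(-c3c(OCc4ccccc4)cc4oc(-c5ccc(OCc6ccccc6)cc5)cc(=O)c4c3OCc3ccccc3)c2)Oc2cc(OCc3ccccc3)cc(OC)c21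
F3 | step 11 | (2R)-7-benzyloxy-5-methoxy-2-[3,4-bis(benzyloxy)-5-(5,7,4'-tri-O-benzylapigenin-6-yl)phenyl]chroman-4-one | O=C1C[C@H](c2cc(OCc3ccccc3)c(OCc3ccccc3)c(-c3c(OCc4ccccc4)cc4oc(-c5ccc(OCc6ccccc6)cc5)cc(=O)c4c3OCc3ccccc3)c2)Oc2cc(OCc3ccccc3)cc(OC)c21
F4 | step 12 | (2S)-7-hydroxy-5-methoxy-2-{3,4-dihydroxy-5-[5,7-dihydroxy-2-(4-hydroxyphenyl)-4-oxo-4H-chromen-6-yl]phenyl}chroman-4-one | O=C1C[C@@H](c2cc(O)c(O)c(-c3c(O)cc4oc(-c5ccc(O)cc5)cc(=O)c4c3O)c2)Oc2cc(O)cc(OC)c21
F5 | step 6 | 3,4-bis(benzyloxy)-5-(tributylstannyl)benzaldehyde | O=Cc1cc(OCc2ccccc2)c(OCc2ccccc2)c([Sn](CCCC)(CCCC)CCCC)c1
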